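**Retrosynthetic overview**
- Target 14 is a 3,6-dihydro-1,2-dioxine whose C6 is a methoxy peroxyketal carbon, so C6 is left unselected and set last by equilibration in acidic methanol; the methyl ester comes from an N-acyl oxazolidinone.
- The strategy rests on C3: it carries ring oxygen O2, is bonded to vinylic C4, and is the beta carbon of the acetate arm. The C3–C4 bond is therefore made by adding a C4 vinyl radical to a beta-peroxyacrylimide (11 to 12), which closes the only ring.
- Precursor 11 comes from conjugate addition of the methoxy hydroperoxide 7 to N-propioloyl oxazolidinone 10.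
- Hydroperoxide 7 comes from the Z-iodoalkenyl dimethyl ketal 6, built from heptadecanoyl chloride and bis(trimethylsilyl)acetylene by acylation, ketalization, iododesilylation and diimide reduction.

Key step: step 8

Remark on the chemistry: C6 is carried as a mixture (racemic in 7 and 11, both epimers in 12 and 13, SMILES left undefined there) and fixed in step 10. The ligand antipode that gives 3S cannot be predicted for this new substrate class; the (3aR,8aS) form is written and its commercial enantiomer is used if a first trial shows the opposite sense.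

**Route**

Step 1
Reactants: 1 heptadecanoyl chloride; 2 bis(trimethylsilyl)acetylene
Product: 3 1-(trimethylsilyl)nonadec-1-yn-3-one
Conditions: AlCl3, CH2Cl2, 0 °C
Reagents that add atoms: none
Why: Friedel–Crafts-type acylation of the bis-silyl alkyne (ipso substitution of one silyl group by the acylium ion) should give the silyl ynone without the over-addition that an acetylide Grignard reagent risks with an acid chloride.

Step 2
Reactants: 3 1-(trimethylsilyl)nonadec-1-yn-3-one
Product: 4 (3,3-dimethoxynonadec-1-yn-1-yl)trimethylsilane
Conditions: HC(OMe)3, MeOH, TsOH·H2O (cat.), rt to 40 °C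
Reagents that add atoms: trimethyl orthoformate COC(OC)OC; methanol CO
Why: Acid-catalysed ketalization driven by the orthoformate as water scavenger; the silyl cap blocks conjugate addition of methanol to the ynone.

Step 3
Reactants: 4 (3,3-dimethoxynonadec-1-yn-1-yl)trimethylsilane
Product: 5 1-iodo-3,3-dimethoxynonadec-1-yne
Conditions: NIS, AgNO3 (cat.), DMF, rt, dark
Reagents that add atoms: N-iodosuccinimide O=C1CCC(=O)N1I
Why: Silver-catalysed iododesilylation through the silver acetylide runs under near-neutral conditions that the ketal should tolerate.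

Step 4
Reactants: 5 1-iodo-3,3-dimethoxynonadec-1-yne
Product: 6 (1Z)-1-iodo-3,3-dimethoxynonadec-1-ene
Conditions: 2-O2NC6H4SO2NHNH2, Et3N, THF/i-PrOH, rt
Reagents that add atoms: none
Why: Diimide reduction; concerted syn transfer of two hydrogens to the iodoalkyne should give the Z-iodoalkene without C–I hydrogenolysis, and the basic medium spares the ketal.

Step 5
Reactants: 6 (1Z)-1-iodo-3,3-dimethoxynonadec-1-ene
Product: 7 (1Z)-3-hydroperoxy-1-iodo-3-methoxynonadec-1-ene (racemic)
Conditions: H2O2·urea, Sc(OTf)3 (cat.), MeOH, 0 °C to rt
Reagents that add atoms: hydrogen peroxide as its urea adduct OO.NC(N)=O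
Why: Lewis-acid-catalysed perhydrolysis of a ketal: the allylic oxocarbenium ion is captured by H2O2, and methanol as solvent should hold the exchange at the mono-hydroperoxy ketal; the new centre forms racemic.

Step 6
Reactants: 8 propiolic acid; 9 oxazolidin-2-one
Product: 10 3-(prop-2-ynoyl)-1,3-oxazolidin-2-one
Conditions: DCC, DMAP (cat.), CH2Cl2, 0 °C
Reagents that add atoms: none
Why: Carbodiimide-mediated N-acylation (Steglich-type coupling) of the oxazolidinone with the alkynoic acid.

Step 7
Reactants: 7 (1Z)-3-hydroperoxy-1-iodo-3-methoxynonadec-1-ene; 10 3-(prop-2-ynoyl)-1,3-oxazolidin-2-one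
Product: 11 3-[(2E)-3-{[(1Z)-1-iodo-3-methoxynonadec-1-en-3-yl]peroxy}prop-2-enoyl]-1,3-oxazolidin-2-one (racemic at the peroxyketal carbon)
Conditions: DABCO (cat.), CH2Cl2, −20 to 0 °C; used promptly, kept cold
Reagents that add atoms: none
Why: Amine-catalysed conjugate (peroxy-Michael) addition of a hydroperoxide to an acetylenic carbonyl compound; DABCO adds first and is displaced by the peroxide anion, which should give the E adduct, and phosphine catalysts are avoided because they reduce hydroperoxides.

Step 8
Reactants: 11 3-[(2E)-3-{[(1Z)-1-iodo-3-methoxynonadec-1-en-3-yl]peroxy}prop-2-enoyl]-1,3-oxazolidin-2-one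
Product: 12 3-{2-[(3S)-6-hexadecyl-6-methoxy-3,6-dihydro-1,2-dioxin-3-yl]acetyl}-1,3-oxazolidin-2-one (3S,6R and 3S,6S epimers together)
Conditions: Mg(NTf2)2 (1.1 equiv), 2,2'-(cyclopropane-1,1-diyl)bis[(3aR,8aS)-3a,8a-dihydro-8H-indeno[1,2-d]oxazole] (1.2 equiv), 4 Å MS, CH2Cl2, rt; then 11, −78 °C; Bu3SnH (1.5 equiv), Et3B, air, −78 °C
Reagents that add atoms: none
Why: Proposed new method: a tributyltin radical abstracts iodine from C4, the sigma vinyl radical (which inverts fast, so the iodoalkene geometry is not critical) adds to the peroxy-bearing beta carbon of the Mg-chelated acrylimide to form C3–C4, and the Lewis-acid-bound alpha-carbonyl radical then takes hydrogen from Bu3SnH. The closest known reaction types are the radical cyclization of beta-alkoxyacrylates to oxacycles and the enantioselective radical conjugate addition to N-enoyl oxazolidinones held by a chiral magnesium bis(oxazoline) complex; a beta-peroxy acceptor and an intramolecular vinyl radical are new here. The 1,2-dioxine ring closes in the 6-exo-trig mode. C3 is the only new stereocentre and is set by the ligand, which shields one face of the s-cis chelated enoyl unit; a full equivalent of the complex is used so that unbound substrate does not cyclize unselectively, while C6 stays unselected until step 10. The step needs iodine abstraction to outrun tin attack on the O–O bond, ring closure to outrun 1,5-hydrogen transfer from OCH3 or C8–H and direct reduction of the vinyl radical, and hydrogen transfer to outrun loss of the beta-peroxy group from the cyclized radical; the fast C–I abstraction, the Lewis-acid-activated acceptor, the low temperature and a tuned tin hydride concentration are meant to secure these. Mg(NTf2)2 is chosen over a magnesium halide because halide ions such as iodide reduce O–O bonds.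

Step 9
Reactants: 12 3-{2-[(3S)-6-hexadecyl-6-methoxy-3,6-dihydro-1,2-dioxin-3-yl]acetyl}-1,3-oxazolidin-2-one
Product: 13 methyl 2-[(3S)-6-hexadecyl-6-methoxy-3,6-dihydro-1,2-dioxin-3-yl]acetate (3S,6R and 3S,6S epimers together)
Conditions: MeOMgBr (premixed from MeMgBr and MeOH), MeOH/CH2Cl2, −20 to 0 °C; aq. NH4Cl
Reagents that add atoms: methanol CO, delivered as bromomagnesium methoxide CO[Mg]Br
Why: Magnesium-chelation-assisted transesterification of the N-acyl oxazolidinone at the exocyclic carbonyl; the weakly basic magnesium methoxide at low temperature should spare the base-sensitive dioxine and leave C3 untouched.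

Step 10
Reactants: 13 methyl 2-[(3S)-6-hexadecyl-6-methoxy-3,6-dihydro-1,2-dioxin-3-yl]acetate
Product: 14 methyl 2-[(3S,6R)-6-hexadecyl-6-methoxy-3,6-dihydro-1,2-dioxin-3-yl]acetate
Conditions: TsOH·H2O (cat.), MeOH, rt; SiO2 chromatography; the 6S-enriched fraction is resubmitted
Reagents that add atoms: methanol CO
Why: Acid-catalysed peroxyketal exchange through the cyclic peroxycarbenium ion equilibrates C6 only, since the C3–O bond is not broken, so the 6R epimer can be separated and the remainder recycled.

**Compound list**
1 | heptadecanoyl chloride | CCCCCCCCCCCCCCCCC(=O)Cl | starting material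
2 | bis(trimethylsilyl)acetylene | C[Si](C)(C)C#C[Si](C)(C)C | starting material
3 | 1-(trimethylsilyl)nonadec-1-yn-3-one | CCCCCCCCCCCCCCCCC(=O)C#C[Si](C)(C)C | intermediate
4 | (3,3-dimethoxynonadec-1-yn-1-yl)trimethylsilane | CCCCCCCCCCCCCCCCC(OC)(OC)C#C[Si](C)(C)C | intermediate
5 | 1-iodo-3,3-dimethoxynonadec-1-yne | CCCCCCCCCCCCCCCCC(OC)(OC)C#CI | intermediate
6 | (1Z)-1-iodo-3,3-dimethoxynonadec-1-ene | CCCCCCCCCCCCCCCCC(OC)(OC)/C=C\I | intermediate
7 | (1Z)-3-hydroperoxy-1-iodo-3-methoxynonadec-1-ene, racemic | CCCCCCCCCCCCCCCCC(OC)(OO)/C=C\I | intermediate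
8 | propiolic acid | C#CC(=O)O | starting material
9 | oxazolidin-2-one | O=C1NCCO1 | starting material
10 | 3-(prop-2-ynoyl)-1,3-oxazolidin-2-one | C#CC(=O)N1CCOC1=O | intermediate
11 | 3-[(2E)-3-{[(1Z)-1-iodo-3-methoxynonadec-1-en-3-yl]peroxy}prop-2-enoyl]-1,3-oxazolidin-2-one, racemic at the peroxyketal carbon | CCCCCCCCCCCCCCCCC(OC)(/C=C\I)OO/C=C/C(=O)N1CCOC1=O | intermediate
12 | 3-{2-[(3S)-6-hexadecyl-6-methoxy-3,6-dihydro-1,2-dioxin-3-yl]acetyl}-1,3-oxazolidin-2-one, C6 epimers (6R and 6S) | CCCCCCCCCCCCCCCCC1(OC)C=C[C@H](CC(=O)N2CCOC2=O)OO1 | intermediate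
13 | methyl 2-[(3S)-6-hexadecyl-6-methoxy-3,6-dihydro-1,2-dioxin-3-yl]acetate, C6 epimers (6R and 6S) | CCCCCCCCCCCCCCCCC1(OC)C=C[C@H](CC(=O)OC)OO1 | intermediate
14 | methyl 2-[(3S,6R)-6-hexadecyl-6-methoxy-3,6-dihydro-1,2-dioxin-3-yl]acetate | CCCCCCCCCCCCCCCC[C@]1(OC)C=C[C@H](CC(=O)OC)OO1 | target

**Step count**
Total steps: 10. Longest linear sequence: 9 (steps 1 to 5, then 7 to 10; step 6 is the side branch).

**Steps most likely to fail**

Step 8 (Proposed new method).
- What may go wrong: the vinyl radical may be reduced, or may shift a hydrogen from OCH3 or C8, before it closes the ring. The cyclized radical may expel the peroxy oxygen. The Lewis acid may trigger heterolytic O–O cleavage with a 1,2-shift (Criegee-type rearrangement) in the vinylogous perester. Face selection at C3 may be poor.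
- Fallback, known chemistry, setting out from 6 and returning at 14: Heck coupling of 6 with methyl acrylate under ligand-free conditions (Pd(OAc)2, Bu4NCl, NaHCO3, DMF, rt), with retention of the Z geometry, should give methyl (2E,4Z)-6,6-dimethoxydocosa-2,4-dienoate F1. Perhydrolysis as in step 5 should give methyl (2E,4Z)-6-hydroperoxy-6-methoxydocosa-2,4-dienoate F2. Et2NH in CF3CH2OH should then bring about intramolecular conjugate addition of the hydroperoxide to C3, giving methyl 2-(6-hexadecyl-6-methoxy-3,6-dihydro-1,2-dioxin-3-yl)acetate F3 as all four stereoisomers. Equilibration of C6 as in step 10, separation of the diastereomers on silica and resolution by preparative HPLC on a chiral stationary phase lead to 14.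

Step 7.
- What may go wrong: the peroxide anion may attack the imide carbonyl (acyl transfer) instead of the alkyne terminus. The amine may oligomerize the ynoyl imide. The vinylogous perester may undergo O–O heterolysis during formation or handling.
- Fallback, setting out from 7 and 9 and returning at 11: DCC coupling of 9 with commercial (E)-3-chloroacrylic acid should give 3-[(2E)-3-chloroprop-2-enoyl]-1,3-oxazolidin-2-one F4. Treating 7 with F4 and Cs2CO3 in MeCN at 0 °C should give 11 by addition–elimination (nucleophilic vinylic substitution) with retention of the E geometry and without any amine nucleophile.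

Step 9.
- What may go wrong: base-induced opening of the dioxine may compete with acyl transfer, either by deprotonation at C3–H with O–O cleavage (Kornblum–DeLaMare fragmentation) or by enolization and beta-elimination of the peroxide, which would also erode C3.
- Fallback, setting out from 12 and returning at 13: LiOH/H2O2 in THF/H2O at 0 °C, where the hydroperoxide anion is far less basic than methoxide and attacks the exocyclic carbonyl, should give 2-[(3S)-6-hexadecyl-6-methoxy-3,6-dihydro-1,2-dioxin-3-yl]acetic acid F5. Esterification with Me3SiCHN2 in MeOH/toluene at 0 °C should then give 13.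

**Further compounds**
F1 | step 8 | methyl (2E,4Z)-6,6-dimethoxydocosa-2,4-dienoate | CCCCCCCCCCCCCCCCC(OC)(OC)/C=C\C=C\C(=O)OC
F2 | step 8 | methyl (2E,4Z)-6-hydroperoxy-6-methoxydocosa-2,4-dienoate, racemic | CCCCCCCCCCCCCCCCC(OC)(OO)/C=C\C=C\C(=O)OC
F3 | step 8 | methyl 2-(6-hexadecyl-6-methoxy-3,6-dihydro-1,2-dioxin-3-yl)acetate, all four stereoisomers | CCCCCCCCCCCCCCCCC1(OC)C=CC(CC(=O)OC)OO1
F4 | step 7 | 3-[(2E)-3-chloroprop-2-enoyl]-1,3-oxazolidin-2-one | O=C(/C=C/Cl)N1CCOC1=O
F5 | step 9 | 2-[(3S)-6-hexadecyl-6-methoxy-3,6-dihydro-1,2-dioxin-3-yl]acetic acid, C6 epimers | CCCCCCCCCCCCCCCCC1(OC)C=C[C@H](CC(=O)O)OO1
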